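Time comes first. The late readings of both runs are flat, with the isomer of the product at 93.4% of the charge and the target at 3.97%. I read the climb to that plateau as first order. The time constant reads 1.84 h in the teal run and 2.08 h in the violet run, so the violet run reads slower. But 30 h is far longer than either, so I take the flask as standing on its plateau.

| setting | teal | violet | flask |
|---|---|---|---|
| solid substrate | 10 mM | 15 mM | 20 mM |
| remark | run made earlier | run made earlier |  |
| time |  |  | 30 h |

| run | time / h | solid substrate / % | target / % | isomer of the product / % |
|---|---|---|---|---|
| teal | 1.33 | 0 | 3.5 | 37.3 |
| teal | 4.00 | 0 | 3.8 | 81.3 |
| teal | 6.00 | 0 | 3.5 | 89.8 |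
| teal | 10.0 | 0.5 | 3.7 | 93.4 |
| teal | 15.0 | 0 | 3.7 | 93.3 |
| teal | 20.0 | 0.5 | 3.9 | 93.9 |
| teal | 25.0 | 0 | 4.3 | 93.1 |
| violet | 3.00 | 0.2 | 3.6 | 65.1 |
| violet | 6.00 | 0.3 | 4.1 | 88.2 |
| violet | 10.0 | 0.4 | 3.8 | 92.9 |
| violet | 15.0 | 0.2 | 4.1 | 93.3 |
| violet | 20.0 | 0.2 | 3.8 | 93.8 |
| violet | 25.0 | 0 | 4.0 | 93.0 |

(each reading ± 0.3 percentage points)

* which holds at 30 h: what has brought the reaction to rest, or that it has not come to rest (for what has run out or reacted, a solid counts together with what of it has only dissolved) (all of the solid substrate has reacted / forward and back rates have come level / it is still moving)
* part of the solid substrate that has turned into other species by 30 h (what has only dissolved does not count)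
* target at 30 h, in percent of the solid substrate charged
* isomer of the product at 30 h, in percent of the solid substrate charged

- given per volume of solution although it is solid: solid substrate
- what was read earlier has a scatter of 0.3 percentage points, one standard deviation
- steps thought possible: starting material <-> target; solid substrate <-> starting material; target <-> isomer of the product
- at the start none of the solid substrate is in solution
- what has only dissolved of solid substrate counts as not reacted
- the reaction counts as stopped when no species that holds the solid substrate changes by six tenths of a point or more over the second half of the time

The large shares are now in hand, so I reckon the small one. The teal run leaves 2.60% of the charge outside target and isomer of the product, and the violet run leaves 2.67%, which averages 2.63%. I call this the remainder, the fraction of the charge still unconverted at rest. Late solid readings stay at or below 0.5%, less than the remainder, so I book it as dissolved starting material, which counts as not reacted. Conversion is then one minus the remainder, 97.4%. The remainder stands above the scatter of 0.3 percentage points, so the charge has not run out, and I call the rest level rates: thermodynamic control.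

The weak link is carrying a fraction to a new charge. If the dissolved amount were a fixed concentration, the teal remainder scaled to the violet charge is 1.73%. The violet run reads 2.67% instead, so I carry the fraction.

The forecast says forward and back rates have come level, with 99.8% converted where I reckon 97.4%, 3.9% target and 93.4% isomer of the product: “I expect the same composition, with conversion essentially complete.”

At 30 h the flask gives 97.6% converted, 3.90% target and 93.7% isomer of the product, and its state is: forward and back rates have come level. Over the second half of the time, no share moves by more than 0.046 points.

    starting material ⇌ target (K = 1.60, k = 0.00950 min⁻¹)
    solid substrate ⇌ starting material, rate k2*(cs2 - [starting material]) while solid is left; crystals form when [starting material] > cs2 (solubility = 9.00 mM, k = 0.0430 min⁻¹)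
    target ⇌ isomer of the product (K = 24.0, k = 0.270 min⁻¹)

The remainder in this flask is 2.40%, against my 2.63%. For the same charge read at 5.0 d, my remainder gives 97.4% converted, and that flask holds 97.6% converted, with 2.4% still there.

The runs were generated by integration with made-up constants, and the scatter is random.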